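**Assumption:** the sense of asymmetric induction of the chiral Brønsted acid in step 6 cannot be derived from the structures alone. The catalyst enantiomer is chosen so that (2S,3S,4S)-13 is formed.

## The problem

Compound 15 is a 4-arylflavan-3-ol: a chroman (ring A fused to the pyran ring C) with the catechol ring B on C2, a hydroxyl on C3 and the 2,4-dihydroxy-3-methoxyphenyl ring D on C4. Ring C carries three contiguous stereocentres, (2R,3S,4R), in the 2,3-trans-3,4-trans arrangement, with all three substituents equatorial. This is the thermodynamically preferred relative configuration, so the substrate can steer the relative stereochemistry, but no stereocentre can be bought and the absolute configuration must come from a chiral catalyst or reagent. C4 is doubly benzylic and lies between two electron-rich rings that each carry an ortho oxygen (O1 on ring A, the 2-hydroxyl on ring D), so the synthesis must ensure that only the ring A oxygen enters the pyran ring. The free polyphenol does not tolerate oxidants, strong base or prolonged exposure to air. The benzylic C2–O1 bond ionises under strong acid, which can open ring C or epimerise C2. The phenols are therefore kept masked to the end and released under neutral conditions, with the ring D methyl ether left intact. The enabling feature is that O1, C8a, C4a and C4 form a latent o-quinone methide: a 2-hydroxybenzhydrol whose carbinol carbon is C4 and already bears ring D loses water under acid to give a heterodiene. The two remaining ring atoms, C2 and C3, are then the two carbons of a ring B styrene whose β-carbon carries a hydroxyl surrogate.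

## Retrosynthesis

**15 from 14.** The five benzyl–oxygen bonds are cut. Benzyl ethers are chosen over silyl or acetal groups because they survive the acid of the key step, organolithium chemistry and basic peroxide. They also fall together in one neutral hydrogenolysis that leaves the methyl ether and the three stereocentres alone. Precursor 14 is the pentabenzyl ether with the C3 hydroxyl free.

**14 from 13.** The C3–O bond is traced back to a C3–B bond. Oxidation of a secondary alkylboronate goes with retention, so C3 is fixed in the ring-forming step and merely revealed here. Bringing oxygen in directly on the alkene as an enol ether would reverse the polarity of the 2π partner and lead to the wrong constitution. A boryl group keeps the styrene polarity.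

**13 from 8 and 11 (through 12).** C3–C4 and O1–C2 are cut together. This single disconnection removes ring C and all three stereocentres and leaves two flat aromatic building blocks. Cutting only O1–C2 or only C4–C4a would leave an acyclic chain whose stereocentres must be set one by one. The forward reaction must:
- ionise racemic 8 to the o-quinone methide 12;
- add the boron-bearing carbon of 11 to C4 and close O1 onto C2;
- keep the boron;
- select one face of C4 under control of a chiral acid.

**8 from 5 and 2 (through 6 and 7).** The C4–aryl bond to ring D is cut. Adding an aryl metal to a salicylaldehyde fixes the position of every oxygen on both rings in advance. The neighbouring cut, C4–C4a by hydroxyalkylation of a phenol, would depend on ortho/para selectivity. The stereocentre of 8 is erased in step 6, so no asymmetric addition is needed.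

**5 from 4 from 3, and 2 from 1.** Only O-benzylations and one electrophilic bromination remain. The bromine goes ortho and para to the two benzyloxy groups of 4, which is the position required for C1 of ring D. In 1 the 4-hydroxyl is alkylated selectively because the 2-hydroxyl is hydrogen-bonded to the formyl group.

**11 from 9 (through 10).** The alkene is cut. A boron-Wittig olefination of aldehyde 9 with the lithiated geminal bis(boronate) 10 gives the (E)-alkenylboronate in one step and avoids a separate alkyne hydroboration.

## Roads not taken

**Alternative 1:** Ring A is taken apart completely (C4a–C5, C4a–C8a, C7–C8, C6–C7) and rebuilt last by a Danheiser benzannulation.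
- Cut and key step: precursor A1 is an acyclic diazo enone whose diazo carbon is the future C4a. It carries the C4–C3–C2 chain with all three stereocentres, and the C2 oxygen bears an ethynyl group. Irradiation causes a Wolff rearrangement to a vinylketene, which adds the tethered alkynyl ether. Opening of the cyclobutenone (4π) and closure (6π) then give phenol A2 with ring A and the pyran ring closed in one cascade.
- Merits: the 7-oxygenation pattern follows from the mechanism, no stereocentre is touched in the key step, and the open question of boron retention does not arise.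
- Weak points: A1 needs the full anti,anti stereotriad on an open chain. It also needs an alkynyl ether on a hindered, ionisable benzylic oxygen (such ethers with β-hydrogens fragment to ketenes on mild heating) and a diazo transfer next to the activated C4–H. A benzene ring that can be bought is instead built over roughly a dozen linear steps.
- Comparison: in reliability of stereochemistry this road is arguably better, because the stereocentres come from established acyclic methods. The chosen plan sets against it a purchased ring A, one catalytic step that makes ring C and all three stereocentres, and about half the length.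

**Alternative 2:** The cut is C4–C4a.
- Cut and key step: precursor A3 is a 1,3-diarylpropan-1-ol in which C2 already bears the 3-benzyloxyphenyl ether, C3 a benzyloxy group and C4 a hydroxyl of either configuration. Acid ionises both epimers to one cation stabilised by ring D. The aryl ether attacks para to its benzyloxy group in a Friedel–Crafts closure to give the hexabenzyl ether A4, with ring D trans to the C3 substituent.
- Merits: it is stereoconvergent at C4, every reaction type is known, and the endgame is the same single hydrogenolysis.
- Weak points: closure between the two oxygens of the aryl ether would give the 5-benzyloxy isomer. The same acid can ionise the C2–O aryl ether, whose carbon bears the donor-rich ring B, and so scramble C2 or expel the phenol. That ether must first be made with clean inversion at a cation-prone centre. The precursor needs some eight or nine linear steps.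
- Comparison: stereoconvergence and full precedent are real advantages over a key step that is untested. The chosen plan sets against them a shorter, convergent route, no regiochemical question on ring A (the nucleophile is the phenol oxygen, not a ring carbon) and one stereo-defining event instead of two.

**Alternative 3:** The cut is O1–C2.
- Cut and key step: precursor A5 is the trans-epoxide of a 2-(1,3-diarylallyl)phenol with C4 in place and the epoxide set by a chiral reagent. Mild acid lets the ring A phenol open the epoxide at benzylic C2 with inversion (6-endo), which closes the pyran ring and frees the C3 hydroxyl to give A6, identical with 14.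
- Merits: only known reaction types are used, no C–B oxidation is needed, and the donor-rich ring B directs opening to C2.
- Weak points: there are two independent stereo-defining operations, with a matched or mismatched case between C4 and the epoxidation reagent. 5-exo attack at C3 to a dihydrobenzofuran competes. The electron-rich aryl epoxide tends to rearrange or open by an SN1 path with loss of stereospecificity at C2. The phenol must be masked during epoxidation.
- Comparison: this road is stronger in precedent and serves below as the fallback for step 6. The chosen plan sets against it about three fewer steps and the creation of C2, C3 and C4 in one event, in which the alkene geometry, not a second chiral reagent, relates C2 to C3.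

Key step: step 6

## Route

Step 1
Reactants: 1 2,4-dihydroxybenzaldehyde
Product: 2 4-(benzyloxy)-2-hydroxybenzaldehyde
Conditions: BnBr (1.05 equiv), NaHCO3, KI (cat.), MeCN, 80 °C
Reagents that add atoms: benzyl bromide, BrCc1ccccc1
Why: Williamson etherification; the 2-hydroxyl is held in a hydrogen bond to the formyl group and is less nucleophilic, so a weak base alkylates only the 4-hydroxyl.

Step 2
Reactants: 3 2-methoxybenzene-1,3-diol (2-methoxyresorcinol)
Product: 4 1,3-bis(benzyloxy)-2-methoxybenzene
Conditions: BnBr (2.3 equiv), K2CO3, DMF, 60 °C
Reagents that add atoms: benzyl bromide, BrCc1ccccc1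
Why: Twofold Williamson etherification of an unhindered resorcinol; no selectivity question arises.

Step 3
Reactants: 4 1,3-bis(benzyloxy)-2-methoxybenzene
Product: 5 1,3-bis(benzyloxy)-4-bromo-2-methoxybenzene
Conditions: NBS (1.0 equiv), MeCN, 0 °C → rt
Reagents that add atoms: N-bromosuccinimide, O=C1CCC(=O)N1Br
Why: Electrophilic aromatic bromination; C4 is ortho to one benzyloxy group and para to the other, whereas C5 is activated only by the flanked, twisted methoxy group, and one equivalent of NBS at low temperature should stop at the monobromide.

Step 4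
Reactants: 5 1,3-bis(benzyloxy)-4-bromo-2-methoxybenzene; 2 4-(benzyloxy)-2-hydroxybenzaldehyde
Product: 8 rac-[4-(benzyloxy)-2-hydroxyphenyl][2,4-bis(benzyloxy)-3-methoxyphenyl]methanol, via aryllithium 6 (not isolated), via sodium phenolate 7 (not isolated)
Conditions: 5, n-BuLi, THF, −78 °C; separately 2, NaH, THF, 0 °C; phenolate solution added to the aryllithium, −78 → 0 °C; aq. NH4Cl
Reagents that add atoms: none
Why: Bromine–lithium exchange outruns benzylic deprotonation at −78 °C, and pre-forming the phenolate of 2 saves a second equivalent of 6; 1,2-addition of an aryllithium to a salicylaldehyde phenolate is the standard route to 2-hydroxybenzhydrols. The new stereocentre is left racemic because step 6 erases it; 8 is acid-sensitive and is purified on base-washed silica or used crude.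

Step 5
Reactants: 9 3,4-bis(benzyloxy)benzaldehyde
Product: 11 2-{(E)-2-[3,4-bis(benzyloxy)phenyl]ethenyl}-4,4,5,5-tetramethyl-1,3,2-dioxaborolane, via lithiated bis(boryl)methane 10 (not isolated)
Conditions: CH2(Bpin)2, LiTMP (from 2,2,6,6-tetramethylpiperidine, n-BuLi), THF, 0 °C; then 9, −78 °C → rt
Reagents that add atoms: bis(4,4,5,5-tetramethyl-1,3,2-dioxaborolan-2-yl)methane, C(B1OC(C)(C)C(C)(C)O1)B1OC(C)(C)C(C)(C)O1
Why: Boron-Wittig reaction; the α-boryl carbanion 10 adds to the aldehyde and syn-elimination of the boron–oxygen pair from the β-alkoxide gives the alkenylboronate, with the aryl group and the remaining boryl group anti in the elimination, hence E.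

Step 6
Reactants: 8 rac-[4-(benzyloxy)-2-hydroxyphenyl][2,4-bis(benzyloxy)-3-methoxyphenyl]methanol; 11 2-{(E)-2-[3,4-bis(benzyloxy)phenyl]ethenyl}-4,4,5,5-tetramethyl-1,3,2-dioxaborolane (1.5 equiv)
Product: 13 2-{(2S,3S,4S)-7-(benzyloxy)-2-[3,4-bis(benzyloxy)phenyl]-4-[2,4-bis(benzyloxy)-3-methoxyphenyl]-3,4-dihydro-2H-chromen-3-yl}-4,4,5,5-tetramethyl-1,3,2-dioxaborolane (2,3-trans-3,4-trans), via o-quinone methide 12 (not isolated)
Conditions: N-(trifluoromethylsulfonyl) 3,3'-bis(2,4,6-triisopropylphenyl)-1,1'-binaphthyl-2,2'-diyl phosphoramide (10 mol %) of the enantiomeric series that gives 13, toluene, −30 → 0 °C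
Reagents that add atoms: none
Why: Proposed new method: the acid dehydrates 8 to the (E)-o-quinone methide 12, which stays hydrogen-bonded, or ion-paired in its O-protonated form, to the chiral phosphoramide anion. The boron-bearing carbon of 11 attacks C4 because the charge building at C2 is stabilised by the para-benzyloxy group of ring B, and the phenolic oxygen closes onto C2 in the same concerted but asynchronous event. The closest known reaction types are the chiral N-triflylphosphoramide- and phosphoric acid-catalysed [4+2] cycloadditions of o-quinone methides, generated in situ, with styrenes, and the Diels–Alder reactions in which alkenyl pinacol boronates keep their boron; a β-borylstyrene has not been shown as the 2π partner of an o-quinone methide. The pyran ring closes by an inverse-demand hetero-[4+2] cycloaddition, with O1=C8a–C4a=C4 as the 4π unit and C2=C3 as the 2π unit. C4 is set by the face of 12 that the catalyst leaves open; C2 and C3 are trans because the E geometry of 11 is carried over suprafacially; the endo placement of ring B over the heterodiene puts the C2 aryl cis to the C4 aryl, so all three substituents are equatorial, which is also the thermodynamically preferred arrangement. Regioselectivity is secured by the donor ring B and by the fact that ring A carries the only free ortho hydroxyl, those of ring D being benzylated. Ring closure must beat loss of boron from the β-boryl benzylic cation, which the hindered, weakly Lewis-acidic pinacol ester, the non-nucleophilic medium and the low temperature are meant to ensure. Enantioselectivity rests on the catalyst alone, since the alkene has no hydrogen-bond donor.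

Step 7
Reactants: 13 2-{(2S,3S,4S)-7-(benzyloxy)-2-[3,4-bis(benzyloxy)phenyl]-4-[2,4-bis(benzyloxy)-3-methoxyphenyl]-3,4-dihydro-2H-chromen-3-yl}-4,4,5,5-tetramethyl-1,3,2-dioxaborolane
Product: 14 (2R,3S,4S)-7-(benzyloxy)-2-[3,4-bis(benzyloxy)phenyl]-4-[2,4-bis(benzyloxy)-3-methoxyphenyl]-3,4-dihydro-2H-chromen-3-ol (2,3-trans-3,4-trans)
Conditions: NaBO3·4H2O, THF/H2O 1:1, rt
Reagents that add atoms: sodium perborate, [Na+].[Na+].O[B-]1(O)OO[B-](O)(O)OO1
Why: Oxidation of a secondary alkylboronate; the peroxide adds to boron and C3 migrates from boron to oxygen with retention, as in the oxidation half of the hydroboration–oxidation of flav-3-enes. Mildly basic perborate is preferred to alkaline peroxide to limit β-elimination across C2–C3.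

Step 8
Reactants: 14 (2R,3S,4S)-7-(benzyloxy)-2-[3,4-bis(benzyloxy)phenyl]-4-[2,4-bis(benzyloxy)-3-methoxyphenyl]-3,4-dihydro-2H-chromen-3-ol
Product: 15 (2R,3S,4R)-2-(3,4-dihydroxyphenyl)-4-(2,4-dihydroxy-3-methoxyphenyl)-3,4-dihydro-2H-chromene-3,7-diol
Conditions: H2 (1 atm), Pd(OH)2 on carbon, THF/MeOH 1:1, rt; filtration and concentration under argon
Reagents that add atoms: none
Why: Hydrogenolysis of five aryl benzyl ethers under neutral conditions, the standard last step for benzylated flavan-3-ols, in which the C2–O1 bond and the C4 aryl bond are kept at atmospheric pressure. No stereocentre is touched; the C4 descriptor changes from S to R only because the substituent priorities change when ring D loses its benzyl groups.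

## Compound list

1 | 2,4-dihydroxybenzaldehyde | O=Cc1ccc(O)cc1O | starting material
2 | 4-(benzyloxy)-2-hydroxybenzaldehyde | O=Cc1ccc(OCc2ccccc2)cc1O | intermediate
3 | 2-methoxybenzene-1,3-diol (2-methoxyresorcinol) | COc1c(O)cccc1O | starting material
4 | 1,3-bis(benzyloxy)-2-methoxybenzene | COc1c(OCc2ccccc2)cccc1OCc1ccccc1 | intermediate
5 | 1,3-bis(benzyloxy)-4-bromo-2-methoxybenzene | COc1c(OCc2ccccc2)ccc(Br)c1OCc1ccccc1 | intermediate
6 | [2,4-bis(benzyloxy)-3-methoxyphenyl]lithium | [Li]c1ccc(OCc2ccccc2)c(OC)c1OCc1ccccc1 | intermediate (not isolated)
7 | sodium 5-(benzyloxy)-2-formylphenolate | O=Cc1ccc(OCc2ccccc2)cc1[O-].[Na+] | intermediate (not isolated)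
8 | rac-[4-(benzyloxy)-2-hydroxyphenyl][2,4-bis(benzyloxy)-3-methoxyphenyl]methanol | OC(c1ccc(OCc2ccccc2)cc1O)c1ccc(OCc2ccccc2)c(OC)c1OCc1ccccc1 | intermediate
9 | 3,4-bis(benzyloxy)benzaldehyde | O=Cc1ccc(OCc2ccccc2)c(OCc2ccccc2)c1 | starting material
10 | [bis(4,4,5,5-tetramethyl-1,3,2-dioxaborolan-2-yl)methyl]lithium | [Li]C(B1OC(C)(C)C(C)(C)O1)B1OC(C)(C)C(C)(C)O1 | intermediate (not isolated)
11 | 2-{(E)-2-[3,4-bis(benzyloxy)phenyl]ethenyl}-4,4,5,5-tetramethyl-1,3,2-dioxaborolane | CC1(C)OB(/C=C/c2ccc(OCc3ccccc3)c(OCc3ccccc3)c2)OC1(C)C | intermediate
12 | (6E)-3-(benzyloxy)-6-{[2,4-bis(benzyloxy)-3-methoxyphenyl]methylidene}cyclohexa-2,4-dien-1-one | O=C1C=C(OCc2ccccc2)C=C/C1=C\c1ccc(OCc2ccccc2)c(OC)c1OCc1ccccc1 | intermediate (not isolated)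
13 | 2-{(2S,3S,4S)-7-(benzyloxy)-2-[3,4-bis(benzyloxy)phenyl]-4-[2,4-bis(benzyloxy)-3-methoxyphenyl]-3,4-dihydro-2H-chromen-3-yl}-4,4,5,5-tetramethyl-1,3,2-dioxaborolane | COc1c(OCc2ccccc2)ccc([C@@H]3c4ccc(OCc5ccccc5)cc4O[C@H](c4ccc(OCc5ccccc5)c(OCc5ccccc5)c4)[C@H]3B6OC(C)(C)C(C)(C)O6)c1OCc1ccccc1 | intermediate
14 | (2R,3S,4S)-7-(benzyloxy)-2-[3,4-bis(benzyloxy)phenyl]-4-[2,4-bis(benzyloxy)-3-methoxyphenyl]-3,4-dihydro-2H-chromen-3-ol | COc1c(OCc2ccccc2)ccc([C@@H]3c4ccc(OCc5ccccc5)cc4O[C@H](c4ccc(OCc5ccccc5)c(OCc5ccccc5)c4)[C@H]3O)c1OCc1ccccc1 | intermediate
15 | (2R,3S,4R)-2-(3,4-dihydroxyphenyl)-4-(2,4-dihydroxy-3-methoxyphenyl)-3,4-dihydro-2H-chromene-3,7-diol | COc1c(O)ccc([C@@H]2c3ccc(O)cc3O[C@H](c3ccc(O)c(O)c3)[C@H]2O)c1O | target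

## Step count and least certain steps

Total: 8 steps. Longest linear sequence: 6 steps (3 → 4 → 5 → 8 → 13 → 14 → 15; steps 2, 3, 4, 6, 7 and 8).

**Step 6 (key step, proposed new method).**
- What may go wrong: boron may be lost from the β-boryl benzylic cation instead of ring closure, so that the alkenyl group is merely transferred to C4. The catalyst may discriminate the faces of 12 poorly, because the alkene offers it no hydrogen-bond donor. The acid may reopen the product at the benzylic C2–O1 bond.
- Fallback (known chemistry; sets out from 8 and 11, returns at 14):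
  - The pinacol ester 11 is cleaved with NaIO4 and NH4OAc in acetone/H2O to (E)-2-[3,4-bis(benzyloxy)phenyl]ethenylboronic acid F1.
  - With (S)-3,3'-dibromo-1,1'-bi-2-naphthol as catalyst (its mirror image would be used if it favours the antipode), F1 transfers its alkenyl group to C4 of 12 formed from 8 in the same flask. This is the known enantioselective conjugate alkenylation of o-quinone methides by alkenylboronates, and it gives 5-(benzyloxy)-2-{(1S,2E)-1-[2,4-bis(benzyloxy)-3-methoxyphenyl]-3-[3,4-bis(benzyloxy)phenyl]prop-2-en-1-yl}phenol F2.
  - The phenol is masked with TBSCl and imidazole as its tert-butyldimethylsilyl ether F3.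
  - Shi epoxidation gives the silyl-protected (S,S)-trans-epoxide F4. The ketone is 1,2:4,5-di-O-isopropylidene-β-L-erythro-2,3-hexodiulo-2,6-pyranose, the mirror image of the fructose-derived ketone, chosen by analogy with trans-β-methylstyrene; the conditions are KHSO5 (as 2KHSO5·KHSO4·K2SO4), K2CO3, MeCN/dimethoxymethane/H2O, 0 °C.
  - Bu4NF buffered with AcOH frees the phenol epoxide F5 (not isolated). Catalytic camphorsulfonic acid in CH2Cl2 at low temperature then closes it 6-endo at benzylic C2 with inversion to give 14.

**Step 7.**
- What may go wrong: C3–B is antiperiplanar to C2–O1, so the boron ate complex may undergo base-triggered anti-elimination and open the pyran ring, in competition with the 1,2-shift. Oxidation of the hindered boronate may also be slow.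
- Fallback (sets out from 13, returns at 14): 13 is converted with KHF2 in MeOH/H2O into potassium trifluoro{(2S,3S,4S)-7-(benzyloxy)-2-[3,4-bis(benzyloxy)phenyl]-4-[2,4-bis(benzyloxy)-3-methoxyphenyl]-3,4-dihydro-2H-chromen-3-yl}borate F6. This stable, already tetracoordinate boron species is oxidised with retention by KHSO5 (as 2KHSO5·KHSO4·K2SO4) in acetone/H2O at rt within minutes and without added base, giving 14.

**Step 4.**
- What may go wrong: addition to the electron-rich phenolate aldehyde may be slow, so that on warming the ortho-benzyloxy aryllithium is consumed by proton transfer, benzylic metalation or Wittig rearrangement. The product may also ionise to 12 on acidic silica and oligomerise.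
- Fallback (sets out from 4, returns at 8, and bypasses 5, 6 and 7): the bond formed is changed from C4–ring D to C4–C4a.
  - Vilsmeier–Haack formylation of 4 (POCl3, DMF) occurs para to a benzyloxy group and gives 2,4-bis(benzyloxy)-3-methoxybenzaldehyde F7.
  - Purchased 3-(benzyloxy)phenol F8 is converted by EtMgBr into bromomagnesium 3-(benzyloxy)phenolate F9 (not isolated).
  - In toluene F9 adds to F7 through a six-membered magnesium chelate, exclusively ortho to the phenolate oxygen and preferentially para to the benzyloxy group (the ortho-specific hydroxyalkylation of magnesium phenolates), to give 8.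

**Step 8.**
- What may go wrong: cleavage of the two hindered benzyl ethers that flank the methoxy group may be incomplete. Prolonged exposure may cause hydrogenolytic opening of the benzylic C2–O1 bond. The free polyphenol may be oxidised by air during isolation.
- Fallback (sets out from 14, returns at 15, no new compound): Lewis-acid debenzylation with BCl3 and pentamethylbenzene as cation scavenger in CH2Cl2 at −78 °C, quenched cold with MeOH. The low temperature is needed to spare the methyl ether and the C2–O1 bond.

## Further compounds

F1 | step 6 | (E)-2-[3,4-bis(benzyloxy)phenyl]ethenylboronic acid | OB(O)/C=C/c1ccc(OCc2ccccc2)c(OCc2ccccc2)c1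
F2 | step 6 | 5-(benzyloxy)-2-{(1S,2E)-1-[2,4-bis(benzyloxy)-3-methoxyphenyl]-3-[3,4-bis(benzyloxy)phenyl]prop-2-en-1-yl}phenol | COc1c(OCc2ccccc2)ccc([C@@H](/C=C/c2ccc(OCc3ccccc3)c(OCc3ccccc3)c2)c2ccc(OCc3ccccc3)cc2O)c1OCc1ccccc1
F3 | step 6 | tert-butyldimethylsilyl ether of F2 (same spatial arrangement at the methine carbon) | COc1c(OCc2ccccc2)ccc([C@@H](/C=C/c2ccc(OCc3ccccc3)c(OCc3ccccc3)c2)c2ccc(OCc3ccccc3)cc2O[Si](C)(C)C(C)(C)C)c1OCc1ccccc1
F4 | step 6 | silyl-protected trans-epoxide: tert-butyl{5-(benzyloxy)-2-([2,4-bis(benzyloxy)-3-methoxyphenyl]{(2S,3S)-3-[3,4-bis(benzyloxy)phenyl]oxiran-2-yl}methyl)phenoxy}dimethylsilane, methine carbon configured as in 14 | COc1c(OCc2ccccc2)ccc([C@@H]([C@@H]2O[C@H]2c2ccc(OCc3ccccc3)c(OCc3ccccc3)c2)c2ccc(OCc3ccccc3)cc2O[Si](C)(C)C(C)(C)C)c1OCc1ccccc1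
F5 | step 6 | free phenol trans-epoxide: 5-(benzyloxy)-2-([2,4-bis(benzyloxy)-3-methoxyphenyl]{(2S,3S)-3-[3,4-bis(benzyloxy)phenyl]oxiran-2-yl}methyl)phenol, methine carbon configured as in 14 | COc1c(OCc2ccccc2)ccc([C@@H]([C@@H]2O[C@H]2c2ccc(OCc3ccccc3)c(OCc3ccccc3)c2)c2ccc(OCc3ccccc3)cc2O)c1OCc1ccccc1
F6 | step 7 | potassium trifluoro{(2S,3S,4S)-7-(benzyloxy)-2-[3,4-bis(benzyloxy)phenyl]-4-[2,4-bis(benzyloxy)-3-methoxyphenyl]-3,4-dihydro-2H-chromen-3-yl}borate | COc1c(OCc2ccccc2)ccc([C@@H]3c4ccc(OCc5ccccc5)cc4O[C@H](c4ccc(OCc5ccccc5)c(OCc5ccccc5)c4)[C@H]3[B-](F)(F)F)c1OCc1ccccc1.[K+]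
F7 | step 4 | 2,4-bis(benzyloxy)-3-methoxybenzaldehyde | O=Cc1ccc(OCc2ccccc2)c(OC)c1OCc1ccccc1
F8 | step 4 | 3-(benzyloxy)phenol (purchased reagent of the fallback) | Oc1cccc(OCc2ccccc2)c1
F9 | step 4 | bromomagnesium 3-(benzyloxy)phenolate | Br[Mg]Oc1cccc(OCc2ccccc2)c1
F0 | step 8 | none | none
A1 | alternative 1 | 6-(benzyloxy)-7-[3,4-bis(benzyloxy)phenyl]-5-[2,4-bis(benzyloxy)-3-methoxyphenyl]-4-diazo-7-(ethynyloxy)hept-1-en-3-one, stereocentres arranged as in 15 | C=CC(=O)C(=[N+]=[N-])[C@@H](c1ccc(OCc2ccccc2)c(OC)c1OCc1ccccc1)[C@H](OCc1ccccc1)[C@@H](c1ccc(OCc2ccccc2)c(OCc2ccccc2)c1)OC#C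
A2 | alternative 1 | 3-(benzyloxy)-2-[3,4-bis(benzyloxy)phenyl]-4-[2,4-bis(benzyloxy)-3-methoxyphenyl]-3,4-dihydro-2H-chromen-7-ol, 2,3-trans-3,4-trans, arranged as in 15 | COc1c(OCc2ccccc2)ccc([C@@H]3c4ccc(O)cc4O[C@H](c4ccc(OCc5ccccc5)c(OCc5ccccc5)c4)[C@H]3OCc3ccccc3)c1OCc1ccccc1
A3 | alternative 2 | 2-(benzyloxy)-3-[3-(benzyloxy)phenoxy]-3-[3,4-bis(benzyloxy)phenyl]-1-[2,4-bis(benzyloxy)-3-methoxyphenyl]propan-1-ol, either C1 epimer, C2 and C3 of the chain arranged as C3 and C2 of 15 | COc1c(OCc2ccccc2)ccc(C(O)[C@H](OCc2ccccc2)[C@@H](c2ccc(OCc3ccccc3)c(OCc3ccccc3)c2)Oc2cccc(OCc3ccccc3)c2)c1OCc1ccccc1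
A4 | alternative 2 | hexabenzyl ether of 15: 3,7-bis(benzyloxy)-2-[3,4-bis(benzyloxy)phenyl]-4-[2,4-bis(benzyloxy)-3-methoxyphenyl]-3,4-dihydro-2H-chromene, 2,3-trans-3,4-trans | COc1c(OCc2ccccc2)ccc([C@@H]3c4ccc(OCc5ccccc5)cc4O[C@H](c4ccc(OCc5ccccc5)c(OCc5ccccc5)c4)[C@H]3OCc3ccccc3)c1OCc1ccccc1
A5 | alternative 3 | free phenol trans-epoxide, identical with F5 | COc1c(OCc2ccccc2)ccc([C@@H]([C@@H]2O[C@H]2c2ccc(OCc3ccccc3)c(OCc3ccccc3)c2)c2ccc(OCc3ccccc3)cc2O)c1OCc1ccccc1
A6 | alternative 3 | pentabenzyl ether of 15 with free C3 hydroxyl, identical with 14 | COc1c(OCc2ccccc2)ccc([C@@H]3c4ccc(OCc5ccccc5)cc4O[C@H](c4ccc(OCc5ccccc5)c(OCc5ccccc5)c4)[C@H]3O)c1OCc1ccccc1
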